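**Plan**

- Retrosynthesis: the caffeoyl ester C–O bond is cut first, then the benzylic O1–C2 bond of the oxolane (leaving an open-chain triol), then the C4–CH2Ar bond (lactone enolate alkylation), and last the C2–C3 bond together with the O–C bond at the CH2O carbon, which are the two oxetane bonds of an aldehyde/furan photoadduct.
- Feature used: the chain CH2O-carbon–C3–C4–C5 of the oxolane carries oxygen on both end carbons and is the four-carbon skeleton of furan; the aryl-bearing C2 is the carbonyl carbon of vanillin.
- Forward: the oxetane ring is closed first (photocycloaddition across the furan 2,3-bond), the remaining enol ether is oxidised to a lactone and benzylated on its convex face, hydride opens both rings to a triol, acid closes the oxolane, and esterification and desilylation finish.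
- Stereochemistry: the absolute configuration is to come from a chiral hydrogen-bonding triplet sensitiser in the photocycloaddition (C5 of the photoadduct becomes C3 of the target); C4 follows from convex-face alkylation and C2 from the trans-selective ring closure.
- Remark: the benzylic centre made in the photocycloaddition is re-set in the oxolane closure, so only C5 of the photoadduct must be delivered in the right absolute sense; the target is the (2R,3S,4S) oxolane (2,3-trans, 3,4-cis); TBS = tert-butyldimethylsilyl.

Key step: step 2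

Step 1
Reactants: 1 vanillin
Product: 2 4-(tert-butyldimethylsilyloxy)-3-methoxybenzaldehyde
Conditions: TBSCl, imidazole, DMF, rt
Reagents that add atoms: tert-butyldimethylsilyl chloride, CC(C)(C)[Si](C)(C)Cl
Why: Imidazole-promoted silyl ether formation masks the phenol, whose O–H would quench the triplet aldehyde by hydrogen transfer in step 2 and consume base in step 6.

Step 2
Reactants: 2 4-(tert-butyldimethylsilyloxy)-3-methoxybenzaldehyde; 3 furan
Product: 5 (1S,5R,6S)-6-[4-(tert-butyldimethylsilyloxy)-3-methoxyphenyl]-2,7-dioxabicyclo[3.2.0]hept-3-ene, via triplet 1,4-biradical 4 (not isolated)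
Conditions: enantiopure xanthone sensitiser carrying a 1,5,7-trimethyl-3-azabicyclo[3.3.1]nonan-2-one lactam site (10 mol%), furan (20 equiv), PhCF3, −25 °C, hν (366 nm)
Reagents that add atoms: none
Why: Proposed new method: the lactam of the sensitiser should hold the formyl group of 2 through N–H···O=C and formyl C–H···O=C hydrogen bonds, so that the aldehyde lies over the xanthone and receives its triplet energy while the carbonyl n-orbital stays free (a Lewis acid on the carbonyl oxygen would remove the nπ* character on which oxetane formation depends). The nπ* triplet then bonds through oxygen to C2 of furan to give the triplet 1,4-biradical 4 (benzylic and allylic radical centres), and after intersystem crossing radical recombination between the benzylic carbon and the former furan C3 closes the four-membered ring. The closest known reactions are the racemic, exo-selective Paternò–Büchi photocycloaddition of aromatic aldehydes with furan and the enantioselective [2+2] photocycloadditions of lactams run with this class of hydrogen-bonding xanthone sensitisers. Of the three new stereocentres, C1 and C5 are tied together by the cis ring fusion, C6 is placed relative to them by the exo preference of the biradical closure (aryl on the convex face), and the absolute sense is to come from the xanthone plane, which covers one face of the bound carbonyl so that C–C closure occurs on the open face; the sensitiser enantiomer that gives the (1S,5R,6S) adduct is used. The step needs regioselectivity (oxygen to the furan α-carbon, secured by the allylic stabilisation of 4), mono-addition (secured by the excess of furan) and enantioselectivity, the last depending on excitation of bound instead of free aldehyde, which is why 366 nm light, low temperature and a non-coordinating solvent are chosen.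

Step 3
Reactants: 5 (1S,5R,6S)-6-[4-(tert-butyldimethylsilyloxy)-3-methoxyphenyl]-2,7-dioxabicyclo[3.2.0]hept-3-ene
Product: 6 (1R,5R,6S)-6-[4-(tert-butyldimethylsilyloxy)-3-methoxyphenyl]-2,7-dioxabicyclo[3.2.0]heptan-3-one
Conditions: pyridinium chlorochromate (C5H5NH[CrO3Cl]), NaOAc, 4 Å molecular sieves, CH2Cl2, 0 °C to rt
Reagents that add atoms: pyridinium chlorochromate, [O-][Cr](=O)(=O)Cl.c1cc[nH+]cc1
Why: Chromium-based oxidation of a cyclic enol ether to the lactone is a known transformation (hexavalent chromium adds to the electron-rich C3=C4 bond and a hydride shift leaves the carbonyl at C3); the acetate buffer guards the acid-labile oxetane acetal and no stereocentre is involved.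

Step 4
Reactants: 2 4-(tert-butyldimethylsilyloxy)-3-methoxybenzaldehyde
Product: 7 [4-(tert-butyldimethylsilyloxy)-3-methoxyphenyl]methanol
Conditions: NaBH4, MeOH/THF, 0 °C
Reagents that add atoms: none
Why: Borohydride reduction of the aryl aldehyde to the benzylic alcohol, brief enough at 0 °C for the aryl silyl ether to survive.

Step 5
Reactants: 7 [4-(tert-butyldimethylsilyloxy)-3-methoxyphenyl]methanol
Product: 8 4-(bromomethyl)-1-(tert-butyldimethylsilyloxy)-2-methoxybenzene
Conditions: CBr4, PPh3, CH2Cl2, 0 °C; used at once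
Reagents that add atoms: carbon tetrabromide, BrC(Br)(Br)Br
Why: Appel bromination converts the benzylic alcohol into the bromide under neutral conditions that spare the silyl ether.

Step 6
Reactants: 6 (1R,5R,6S)-6-[4-(tert-butyldimethylsilyloxy)-3-methoxyphenyl]-2,7-dioxabicyclo[3.2.0]heptan-3-one; 8 4-(bromomethyl)-1-(tert-butyldimethylsilyloxy)-2-methoxybenzene
Product: 10 (1R,4S,5R,6S)-4-[4-(tert-butyldimethylsilyloxy)-3-methoxybenzyl]-6-[4-(tert-butyldimethylsilyloxy)-3-methoxyphenyl]-2,7-dioxabicyclo[3.2.0]heptan-3-one, via lithium enolate 9 (not isolated)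
Conditions: LiN(SiMe3)2, THF, −78 °C; then 8, DMPU, −78 to −40 °C
Reagents that add atoms: none
Why: SN2 alkylation of a γ-alkoxy-γ-butyrolactone lithium enolate with a benzylic bromide is a standard operation of dibenzylbutyrolactone lignan synthesis; the bromide approaches the convex face of the cis-fused bicycle, anti to the oxetane, which sets C4 as S with the arylmethyl group trans to the C5–C6 bond, the arrangement also favoured at equilibrium.

Step 7
Reactants: 10 (1R,4S,5R,6S)-4-[4-(tert-butyldimethylsilyloxy)-3-methoxybenzyl]-6-[4-(tert-butyldimethylsilyloxy)-3-methoxyphenyl]-2,7-dioxabicyclo[3.2.0]heptan-3-one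
Product: 11 (2S,3S)-2-[4-(tert-butyldimethylsilyloxy)-3-methoxybenzyl]-3-[(S)-hydroxy[4-(tert-butyldimethylsilyloxy)-3-methoxyphenyl]methyl]butane-1,4-diol
Conditions: LiBH4, THF, 0 °C to rt; aq. NH4Cl
Reagents that add atoms: none
Why: Lactone reduction with LiBH4: hydride addition at C3 expels the acetal oxygen, the hemiacetal alkoxide so formed opens the oxetane to an aldehyde at C1, and both aldehydes should be reduced faster than retro-aldol cleavage, so the bicycle unravels to the triol with its three stereocentres untouched.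

Step 8
Reactants: 11 (2S,3S)-2-[4-(tert-butyldimethylsilyloxy)-3-methoxybenzyl]-3-[(S)-hydroxy[4-(tert-butyldimethylsilyloxy)-3-methoxyphenyl]methyl]butane-1,4-diol
Product: 12 [(2R,3S,4S)-4-[4-(tert-butyldimethylsilyloxy)-3-methoxybenzyl]-2-[4-(tert-butyldimethylsilyloxy)-3-methoxyphenyl]oxolan-3-yl]methanol
Conditions: camphorsulfonic acid (5 mol%), CH2Cl2, 0 °C
Reagents that add atoms: none
Why: Acid-catalysed SN1 cycloetherification: the para-silyloxybenzylic alcohol ionises and the C1 hydroxyl (next to the arylmethyl-bearing carbon) closes the five-membered ring, the other primary hydroxyl being able to give only an oxetane; the aryl group takes the position trans to the neighbouring CH2OH (new C2 = R), as known for acid cyclisation of 7-hydroxysecoisolariciresinol-type triols to lariciresinol-type oxolanes.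

Step 9
Reactants: 13 caffeic acid
Product: 15 (E)-3-[3,4-bis(tert-butyldimethylsilyloxy)phenyl]prop-2-enoic acid, via tris-silyl caffeate 14 (not isolated)
Conditions: TBSCl (3.5 equiv), imidazole, DMF, rt; then AcOH/THF/H2O, rt
Reagents that add atoms: tert-butyldimethylsilyl chloride, CC(C)(C)[Si](C)(C)Cl
Why: Exhaustive silylation followed by selective hydrolysis of the labile silyl ester (aryl silyl ethers withstand aqueous acetic acid) gives the catechol-protected acid with the E alkene unchanged.

Step 10
Reactants: 12 [(2R,3S,4S)-4-[4-(tert-butyldimethylsilyloxy)-3-methoxybenzyl]-2-[4-(tert-butyldimethylsilyloxy)-3-methoxyphenyl]oxolan-3-yl]methanol; 15 (E)-3-[3,4-bis(tert-butyldimethylsilyloxy)phenyl]prop-2-enoic acid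
Product: 16 [(2R,3S,4S)-4-[4-(tert-butyldimethylsilyloxy)-3-methoxybenzyl]-2-[4-(tert-butyldimethylsilyloxy)-3-methoxyphenyl]oxolan-3-yl]methyl (E)-3-[3,4-bis(tert-butyldimethylsilyloxy)phenyl]prop-2-enoate
Conditions: N,N'-diisopropylcarbodiimide, DMAP (cat.), CH2Cl2, 0 °C to rt
Reagents that add atoms: none
Why: Steglich esterification (carbodiimide activation, DMAP acyl transfer) of the only free hydroxyl of 12; no stereocentre is involved and the E alkene is retained.

Step 11
Reactants: 16 [(2R,3S,4S)-4-[4-(tert-butyldimethylsilyloxy)-3-methoxybenzyl]-2-[4-(tert-butyldimethylsilyloxy)-3-methoxyphenyl]oxolan-3-yl]methyl (E)-3-[3,4-bis(tert-butyldimethylsilyloxy)phenyl]prop-2-enoate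
Product: 17 [(2R,3S,4S)-2-(4-hydroxy-3-methoxyphenyl)-4-(4-hydroxy-3-methoxybenzyl)oxolan-3-yl]methyl (E)-3-(3,4-dihydroxyphenyl)prop-2-enoate
Conditions: Bu4NF, AcOH (1:1), THF, 0 °C
Reagents that add atoms: none
Why: Fluoride cleavage of the four aryl silyl ethers, buffered with acetic acid so that the liberated phenoxides neither attack the ester nor oxidise, and mild enough to leave the acid-sensitive 2-aryl oxolane and the cinnamate alone.

**Compound list**

1 | vanillin (4-hydroxy-3-methoxybenzaldehyde) | COc1cc(C=O)ccc1O | starting material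
2 | 4-(tert-butyldimethylsilyloxy)-3-methoxybenzaldehyde | COc1cc(C=O)ccc1O[Si](C)(C)C(C)(C)C | intermediate
3 | furan | c1ccoc1 | starting material
4 | triplet 1,4-biradical: 2-(arylmethyloxy)-2,3-dihydrofuran with radical centres at the benzylic carbon and at ring C3 (allylic); acetal carbon configured as C1 of 5; aryl = 4-(tert-butyldimethylsilyloxy)-3-methoxyphenyl | [CH]1C=CO[C@H]1O[CH]c2ccc(O[Si](C)(C)C(C)(C)C)c(OC)c2 | intermediate (not isolated)
5 | (1S,5R,6S)-6-[4-(tert-butyldimethylsilyloxy)-3-methoxyphenyl]-2,7-dioxabicyclo[3.2.0]hept-3-ene (cis-fused, aryl exo) | C1=CO[C@H]2O[C@H](c3ccc(O[Si](C)(C)C(C)(C)C)c(OC)c3)[C@@H]12 | intermediate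
6 | (1R,5R,6S)-6-[4-(tert-butyldimethylsilyloxy)-3-methoxyphenyl]-2,7-dioxabicyclo[3.2.0]heptan-3-one | C1C(=O)O[C@H]2O[C@H](c3ccc(O[Si](C)(C)C(C)(C)C)c(OC)c3)[C@@H]12 | intermediate
7 | [4-(tert-butyldimethylsilyloxy)-3-methoxyphenyl]methanol | COc1cc(CO)ccc1O[Si](C)(C)C(C)(C)C | intermediate
8 | 4-(bromomethyl)-1-(tert-butyldimethylsilyloxy)-2-methoxybenzene | COc1cc(CBr)ccc1O[Si](C)(C)C(C)(C)C | intermediate
9 | lithium enolate of 6 (O–Li on C3, C3=C4) | C1=C(O[Li])O[C@H]2O[C@H](c3ccc(O[Si](C)(C)C(C)(C)C)c(OC)c3)[C@@H]12 | intermediate (not isolated)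
10 | (1R,4S,5R,6S)-4-[4-(tert-butyldimethylsilyloxy)-3-methoxybenzyl]-6-[4-(tert-butyldimethylsilyloxy)-3-methoxyphenyl]-2,7-dioxabicyclo[3.2.0]heptan-3-one (arylmethyl exo) | [C@@H]1(Cc4ccc(O[Si](C)(C)C(C)(C)C)c(OC)c4)C(=O)O[C@H]2O[C@H](c3ccc(O[Si](C)(C)C(C)(C)C)c(OC)c3)[C@@H]12 | intermediate
11 | (2S,3S)-2-[4-(tert-butyldimethylsilyloxy)-3-methoxybenzyl]-3-[(S)-hydroxy[4-(tert-butyldimethylsilyloxy)-3-methoxyphenyl]methyl]butane-1,4-diol | OC[C@@H](Cc1ccc(O[Si](C)(C)C(C)(C)C)c(OC)c1)[C@@H](CO)[C@H](O)c1ccc(O[Si](C)(C)C(C)(C)C)c(OC)c1 | intermediate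
12 | [(2R,3S,4S)-4-[4-(tert-butyldimethylsilyloxy)-3-methoxybenzyl]-2-[4-(tert-butyldimethylsilyloxy)-3-methoxyphenyl]oxolan-3-yl]methanol | COc1cc(C[C@@H]2CO[C@@H](c3ccc(O[Si](C)(C)C(C)(C)C)c(OC)c3)[C@@H]2CO)ccc1O[Si](C)(C)C(C)(C)C | intermediate
13 | caffeic acid ((E)-3-(3,4-dihydroxyphenyl)prop-2-enoic acid) | OC(=O)/C=C/c1ccc(O)c(O)c1 | starting material
14 | tert-butyldimethylsilyl (E)-3-[3,4-bis(tert-butyldimethylsilyloxy)phenyl]prop-2-enoate | CC(C)(C)[Si](C)(C)OC(=O)/C=C/c1ccc(O[Si](C)(C)C(C)(C)C)c(O[Si](C)(C)C(C)(C)C)c1 | intermediate (not isolated)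
15 | (E)-3-[3,4-bis(tert-butyldimethylsilyloxy)phenyl]prop-2-enoic acid | OC(=O)/C=C/c1ccc(O[Si](C)(C)C(C)(C)C)c(O[Si](C)(C)C(C)(C)C)c1 | intermediate
16 | [(2R,3S,4S)-4-[4-(tert-butyldimethylsilyloxy)-3-methoxybenzyl]-2-[4-(tert-butyldimethylsilyloxy)-3-methoxyphenyl]oxolan-3-yl]methyl (E)-3-[3,4-bis(tert-butyldimethylsilyloxy)phenyl]prop-2-enoate | COc1cc(C[C@@H]2CO[C@@H](c3ccc(O[Si](C)(C)C(C)(C)C)c(OC)c3)[C@@H]2COC(=O)/C=C/c2ccc(O[Si](C)(C)C(C)(C)C)c(O[Si](C)(C)C(C)(C)C)c2)ccc1O[Si](C)(C)C(C)(C)C | intermediate
17 | [(2R,3S,4S)-2-(4-hydroxy-3-methoxyphenyl)-4-(4-hydroxy-3-methoxybenzyl)oxolan-3-yl]methyl (E)-3-(3,4-dihydroxyphenyl)prop-2-enoate | COc1cc(C[C@@H]2CO[C@@H](c3ccc(O)c(OC)c3)[C@@H]2COC(=O)/C=C/c2ccc(O)c(O)c2)ccc1O | target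

Total step count: 11. Longest linear sequence: 8 steps (steps 1, 2, 3, 6, 7, 8, 10, 11).

**Steps most likely to fail**

1. Step 2 (Proposed new method). Weak one-point binding of the aldehyde, direct excitation of unbound aldehyde and slow cycloaddition of an electron-rich aldehyde could each erode the enantiomeric purity. The fallback uses known chemistry and sets out from 2 and 3. Irradiation of 2 in neat furan through Pyrex without any chiral additive is the established racemic, exo-selective Paternò–Büchi reaction. It should give 5 together with its mirror image, (1R,5S,6R)-6-[4-(tert-butyldimethylsilyloxy)-3-methoxyphenyl]-2,7-dioxabicyclo[3.2.0]hept-3-ene F1. Oxidation of the mixture as in step 3 should give 6 together with (1S,5S,6R)-6-[4-(tert-butyldimethylsilyloxy)-3-methoxyphenyl]-2,7-dioxabicyclo[3.2.0]heptan-3-one F2. Preparative chromatography on a chiral stationary phase (amylose tris(3,5-dimethylphenylcarbamate), CO2/iPrOH) would separate the two lactones. The route is rejoined at 6, whose configuration would be confirmed by carrying a sample on to 12 and desilylating it for comparison with lariciresinol.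

2. Step 3. Acid-promoted opening of the oxetane acetal, followed by aromatisation to a 3-furyl carbinol, could outrun the chromium oxidation and erase C1 and C5. The fallback sets out from 5 and avoids acid altogether. NBS in THF/H2O with NaHCO3 at 0 °C should add bromine to C4 from the convex face and water to C3, giving (1R,4S,5R,6S)-4-bromo-6-[4-(tert-butyldimethylsilyloxy)-3-methoxyphenyl]-2,7-dioxabicyclo[3.2.0]heptan-3-ol F3 as a mixture at C3. Oxidation of this lactol with Pr4N[RuO4] and N-methylmorpholine N-oxide should give (1R,4S,5R,6S)-4-bromo-6-[4-(tert-butyldimethylsilyloxy)-3-methoxyphenyl]-2,7-dioxabicyclo[3.2.0]heptan-3-one F4. Radical debromination with Bu3SnH and AIBN in toluene then returns the route to 6.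

3. Step 8. The benzylic cation may instead be captured by the electron-rich arylmethyl ring (Friedel–Crafts closure to an aryltetralin), or the ring may close with incomplete trans selectivity at C2. The fallback sets out from 11 and changes the end game to a protecting-group-free one. Bu4NF/AcOH should free both phenols to give (2S,3S)-2-(4-hydroxy-3-methoxybenzyl)-3-[(S)-hydroxy(4-hydroxy-3-methoxyphenyl)methyl]butane-1,4-diol F5. With the para-hydroxyl free, water is lost under very mild acid (dilute formic acid in aqueous MeCN, rt) by way of a para-quinone methide, which the primary hydroxyl traps. This is the known cyclisation of 7-hydroxysecoisolariciresinol and should give 4-[(2R,3S,4S)-4-(4-hydroxy-3-methoxybenzyl)-3-(hydroxymethyl)oxolan-2-yl]-2-methoxyphenol F6. A Mitsunobu esterification with unprotected caffeic acid 13 (PPh3, DIAD, THF, 0 °C) activates only the aliphatic primary alcohol and leaves the phenols alone, so it comes back to the route at 17.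

Further compounds
F1 | step 2 | (1R,5S,6R)-6-[4-(tert-butyldimethylsilyloxy)-3-methoxyphenyl]-2,7-dioxabicyclo[3.2.0]hept-3-ene | C1=CO[C@@H]2O[C@@H](c3ccc(O[Si](C)(C)C(C)(C)C)c(OC)c3)[C@H]12
F2 | step 2 | (1S,5S,6R)-6-[4-(tert-butyldimethylsilyloxy)-3-methoxyphenyl]-2,7-dioxabicyclo[3.2.0]heptan-3-one | C1C(=O)O[C@@H]2O[C@@H](c3ccc(O[Si](C)(C)C(C)(C)C)c(OC)c3)[C@H]12
F3 | step 3 | (1R,4S,5R,6S)-4-bromo-6-[4-(tert-butyldimethylsilyloxy)-3-methoxyphenyl]-2,7-dioxabicyclo[3.2.0]heptan-3-ol (mixture at C3) | [C@@H]1(Br)C(O)O[C@H]2O[C@H](c3ccc(O[Si](C)(C)C(C)(C)C)c(OC)c3)[C@@H]12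
F4 | step 3 | (1R,4S,5R,6S)-4-bromo-6-[4-(tert-butyldimethylsilyloxy)-3-methoxyphenyl]-2,7-dioxabicyclo[3.2.0]heptan-3-one | [C@@H]1(Br)C(=O)O[C@H]2O[C@H](c3ccc(O[Si](C)(C)C(C)(C)C)c(OC)c3)[C@@H]12
F5 | step 8 | (2S,3S)-2-(4-hydroxy-3-methoxybenzyl)-3-[(S)-hydroxy(4-hydroxy-3-methoxyphenyl)methyl]butane-1,4-diol | OC[C@@H](Cc1ccc(O)c(OC)c1)[C@@H](CO)[C@H](O)c1ccc(O)c(OC)c1
F6 | step 8 | 4-[(2R,3S,4S)-4-(4-hydroxy-3-methoxybenzyl)-3-(hydroxymethyl)oxolan-2-yl]-2-methoxyphenol | COc1cc(C[C@@H]2CO[C@@H](c3ccc(O)c(OC)c3)[C@@H]2CO)ccc1O
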